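The ratio E of side product to target at the outlet or end gives what is asked. A side product weighs two, so the share of target, a selectivity, is 1/(1+2E).

| setting | autumn | dusk | winter |
|---|---|---|---|
| substrate | 0.35 M | 0.35 M | 0.35 M |
| remark | one stirred flow tank at steady state, fed with the mixture as stated, mean residence time 2.0 min | one stirred flow tank at steady state, fed with the mixture as stated, mean residence time 10.0 min | a closed flask charged with all of it at once and left for 2.0 min |
| time |  |  | 2.0 min |

* the set-up with the highest share of target in all that became target or side product, at the outlet or at the end ("none" if the first two lie within 2 percentage points) (autumn / dusk / winter / none)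
* share of target in all that became target or side product, at the outlet or at the end, autumn
* share of target in all that became target or side product, at the outlet or at the end, dusk
* share of target in all that became target or side product, at the outlet or at the end, winter

- in percentages every species weighs as the substrate in it: one side product counts as two
- the stated concentrations are those of everything mixed, before any reaction; amounts are the same in each set-up
- run time (winter): 2.0 min

    substrate ⇌ intermediate B (K1 = 1.1, k1 = 8.8 × 10⁻⁴ s⁻¹)
    substrate + target → side product (k2 = 0.040 M⁻¹ s⁻¹)
    intermediate A → target (k3 = 0.0060 s⁻¹)
    intermediate A ⇌ intermediate B (k4 = 0.0033 s⁻¹)
    intermediate B → decomposed reagent (k5 = 0.0061 s⁻¹)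
    substrate ⇌ intermediate A (K6 = 1.6, k6 = 0.0098 s⁻¹)

In a stirred tank, the balance on side product gives E = κSτ, with κ = 0.040 M⁻¹ s⁻¹ for substrate + target, S the outlet substrate and τ the residence time. So you need S. Substrate leaves forward towards both intermediates at λ = 0.641 min⁻¹. If you count no return, S is the charge 0.35 M divided by 1 + λτ, which gives 0.153 M in autumn and 0.0472 M in dusk. My tank shares are then 40.4% and 30.6%.

But the winter flask starts without target, which must wait for intermediate A. Early on target grows as the square of time, so its mean time in the flask is about a third of the run. If you again count no return, mean substrate over the winter run is about 0.197 M. So the exposure, κ times substrate times the mean time target has stood, is 0.316, which gives 61.3%. My pick is winter.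

The forecast chose winter, with 38.3% (36% to 41%), 27.2% (25% to 30%) and 60% (55% to 65%), holding that “the longer tank loses more target despite its lower substrate level”.

The simulation gives winter, with 38.3%, 27.2% and 58.3%.

Read from these shares, E is 0.804 in the autumn tank and 0.358 in the winter flask, so over the same 2.0 min the tank holds about twice as much side product per target. Left for 20.0 min, ten times as long, the winter flask shows a share of 42.8%, so its E reads 0.668, about twice the 0.316 reckoned for 2.0 min.

Its constants are those of an exercise, and the outcome is calculated.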